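**Plan**

- Retrosynthesis: (i) cut the carbinol C–aryl bond (aryl Grignard + aldehyde); (ii) cut the benzylic CH2–aryl bond, taken back at the ketone oxidation level to an arylzinc and a meso anhydride; (iii) take the anhydride back to cis-oxolane-3,4-dicarboxylic acid and then to furan-3,4-dicarboxylic acid.
- Forward: the oxolane ring arises by hydrogenation of the furan. A temporary second ring (the anhydride, 3,7-dioxabicyclo[3.3.0]octane-2,4-dione) is closed and then opened by the first aryl group. The ketone is reduced to CH2, the acid is taken to the aldehyde, and the second aryl group (same bromide) is added.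
- Enabling feature: C3 and C4 of the oxolane are cis and each carries one exocyclic carbon bound to the same 3-hydroxy-4-methoxyphenyl group. With both exocyclic carbons as C=O tied through an anhydride oxygen, the bicycle has a mirror plane through the oxolane O1 and the anhydride oxygen, so one chiral catalyst can set C3 and C4 together while it forms the aryl–C bond.
- Stereochemistry: the cis relation comes from syn hydrogenation and the cis-only ring fusion. The absolute configuration of C3/C4 comes from the chiral Rh catalyst choosing one of two enantiotopic C(=O)–O bonds. The carbinol centre comes from Felkin–Anh/chelate-controlled Grignard addition to the cis aldehyde.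

Key step: step 4

Remark: which enantiomer of the PHOX ligand gives the (3S,4R) keto acid on this anhydride has to be read from a first run; the route is written for that enantiomer (both are sold), and the same holds for quinidine versus quinine in the fallback.

**Route**

Step 1
Reactants: 1 5-bromo-2-methoxyphenol
Product: 2 (5-bromo-2-methoxyphenoxy)tri(propan-2-yl)silane
Conditions: TIPSCl, imidazole, DMF, rt
Reagents that add atoms: triisopropylsilyl chloride, CC(C)[Si](Cl)(C(C)C)C(C)C
Why: O-silylation of a phenol with a silyl chloride and imidazole should mask the acidic OH for the organometallic steps, and the aryl TIPS ether should survive acid, hydrogenation and borane.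

Step 2
Reactants: 3 furan-3,4-dicarboxylic acid
Product: 4 cis-oxolane-3,4-dicarboxylic acid (meso, 3R,4S)
Conditions: H2 (50 bar), 5% Rh/Al2O3, H2O, 80 °C
Reagents that add atoms: none
Why: Heterogeneous hydrogenation (dearomatisation) of the furan should deliver all hydrogen from the catalyst face, so C3 and C4 are formed together as the cis, meso pair.

Step 3
Reactants: 4 cis-oxolane-3,4-dicarboxylic acid
Product: 5 cis-3,7-dioxabicyclo[3.3.0]octane-2,4-dione (meso, 1R,5S)
Conditions: Ac2O, 120 °C; evaporation
Reagents that add atoms: none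
Why: Cyclodehydration of a cis-1,2-diacid with acetic anhydride gives the five-membered cyclic anhydride, and since only the cis acid can close, the step also secures the cis ring fusion.

Step 4
Reactants: 2 (5-bromo-2-methoxyphenoxy)tri(propan-2-yl)silane; 5 cis-3,7-dioxabicyclo[3.3.0]octane-2,4-dione
Product: 8 (3S,4R)-4-[4-methoxy-3-(triisopropylsilyloxy)benzoyl]oxolane-3-carboxylic acid, via aryllithium 6 (not isolated), via arylzinc triflate 7 (not isolated)
Conditions: 2, n-BuLi, THF, −78 °C; Zn(OTf)2, −78 °C → rt; then 5, [Rh(cod)Cl]2 (5 mol%), t-Bu-PHOX (10 mol%), THF/DMF, 50 °C; 1 M HCl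
Reagents that add atoms: none
Why: Rh(I)–PHOX should insert into one acyl C–O bond of the anhydride to give an acyl–Rh carboxylate, the aryl group is then transferred from zinc, and reductive elimination forms the aryl–C(=O) bond; the zinc carboxylate is protonated on work-up. The closest known reaction type is the Rh- or Pd-catalysed enantioselective desymmetrising acylation of organozinc reagents with meso cyclic succinic anhydrides. No ring is closed; the temporary anhydride ring is opened. No stereocentre is created, but C3 and C4, mirror images of each other in 5, become distinguishable: the chiral ligand on Rh decides which of the two enantiotopic C(=O)–O bonds is cleaved and so fixes the absolute configuration of both at once, the cis relation being carried over from the ring fusion. The step needs enantiotopic-group selectivity and mono-addition: the mirror plane through both ring oxygens of 5 makes the two carbonyls equal except towards the chiral catalyst, and the arylzinc adds neither to the ketone nor to the zinc carboxylate of the product.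

Step 5
Reactants: 8 (3S,4R)-4-[4-methoxy-3-(triisopropylsilyloxy)benzoyl]oxolane-3-carboxylic acid
Product: 9 (3S,4R)-4-[[4-methoxy-3-(triisopropylsilyloxy)phenyl]methyl]oxolane-3-carboxylic acid
Conditions: H2 (4 bar), 10% Pd/C, AcOH, 50 °C
Reagents that add atoms: none
Why: Catalytic hydrogenolysis of an electron-rich aryl ketone to the methylene group, by way of the benzylic alcohol or its lactone with the cis acid (the classical reduction of aroyl acids to arylalkyl acids), should remove the helper oxygen in a non-basic medium that leaves C3 and C4 untouched.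

Step 6
Reactants: 9 (3S,4R)-4-[[4-methoxy-3-(triisopropylsilyloxy)phenyl]methyl]oxolane-3-carboxylic acid
Product: 10 [(3R,4R)-4-[[4-methoxy-3-(triisopropylsilyloxy)phenyl]methyl]oxolan-3-yl]methanol
Conditions: BH3·THF, THF, 0 °C → rt; MeOH, then H2O
Reagents that add atoms: none
Why: Borane reduces a carboxylic acid chemoselectively to the primary alcohol through the acyloxyborane, without touching the aryl silyl ether or the ring stereocentres (the descriptor at C3 changes only through the priority rules).

Step 7
Reactants: 10 [(3R,4R)-4-[[4-methoxy-3-(triisopropylsilyloxy)phenyl]methyl]oxolan-3-yl]methanol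
Product: 11 (3S,4R)-4-[[4-methoxy-3-(triisopropylsilyloxy)phenyl]methyl]oxolane-3-carbaldehyde
Conditions: Dess–Martin periodinane, CH2Cl2, 0 °C → rt
Reagents that add atoms: none
Why: Dess–Martin oxidation works under near-neutral conditions, so the aldehyde should form without enolisation and the cis relation at C3 should be kept.

Step 8
Reactants: 11 (3S,4R)-4-[[4-methoxy-3-(triisopropylsilyloxy)phenyl]methyl]oxolane-3-carbaldehyde; 2 (5-bromo-2-methoxyphenoxy)tri(propan-2-yl)silane
Product: 13 (S)-[4-methoxy-3-(triisopropylsilyloxy)phenyl][(3S,4R)-4-[[4-methoxy-3-(triisopropylsilyloxy)phenyl]methyl]oxolan-3-yl]methanol, via arylmagnesium bromide 12 (not isolated)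
Conditions: 2, Mg (I2 cat.), THF, 40 °C; then 11, THF, −78 °C; aq. NH4Cl
Reagents that add atoms: none
Why: Grignard addition to an α-branched aldehyde under Felkin–Anh control should set the (S) carbinol centre, because the aryl group attacks anti to the C3–C4 ring bond (C4 with its cis benzyl group is the large α-substituent) with the ring CH2 inside, and a magnesium chelate between the carbonyl oxygen and the ring oxygen exposes the same face.

Step 9
Reactants: 13 (S)-[4-methoxy-3-(triisopropylsilyloxy)phenyl][(3S,4R)-4-[[4-methoxy-3-(triisopropylsilyloxy)phenyl]methyl]oxolan-3-yl]methanol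
Product: 14 (S)-(3-hydroxy-4-methoxyphenyl)[(3S,4R)-4-[(3-hydroxy-4-methoxyphenyl)methyl]oxolan-3-yl]methanol (CNP0108210.1)
Conditions: TBAF, THF, 0 °C; H2O
Reagents that add atoms: none
Why: Fluoride cleaves both aryl silyl ethers through Si–F bond formation, and the benzylic carbinol should be safe under these basic conditions because its para oxygen is a methyl ether and cannot open a quinone methide path.

**Compound list**

1 | 5-bromo-2-methoxyphenol | COc1ccc(Br)cc1O | starting material
2 | (5-bromo-2-methoxyphenoxy)tri(propan-2-yl)silane | COc1ccc(Br)cc1O[Si](C(C)C)(C(C)C)C(C)C | intermediate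
3 | furan-3,4-dicarboxylic acid | OC(=O)c1cocc1C(=O)O | starting material
4 | cis-oxolane-3,4-dicarboxylic acid (meso) | OC(=O)[C@H]1COC[C@H]1C(=O)O | intermediate
5 | cis-3,7-dioxabicyclo[3.3.0]octane-2,4-dione (meso) | O=C1OC(=O)[C@H]2COC[C@H]21 | intermediate
6 | [4-methoxy-3-(triisopropylsilyloxy)phenyl]lithium | COc1ccc([Li])cc1O[Si](C(C)C)(C(C)C)C(C)C | intermediate
7 | [4-methoxy-3-(triisopropylsilyloxy)phenyl]zinc trifluoromethanesulfonate | COc1ccc([Zn]OS(=O)(=O)C(F)(F)F)cc1O[Si](C(C)C)(C(C)C)C(C)C | intermediate
8 | (3S,4R)-4-[4-methoxy-3-(triisopropylsilyloxy)benzoyl]oxolane-3-carboxylic acid | COc1ccc(C(=O)[C@H]2COC[C@H]2C(=O)O)cc1O[Si](C(C)C)(C(C)C)C(C)C | intermediate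
9 | (3S,4R)-4-[[4-methoxy-3-(triisopropylsilyloxy)phenyl]methyl]oxolane-3-carboxylic acid | COc1ccc(C[C@H]2COC[C@H]2C(=O)O)cc1O[Si](C(C)C)(C(C)C)C(C)C | intermediate
10 | [(3R,4R)-4-[[4-methoxy-3-(triisopropylsilyloxy)phenyl]methyl]oxolan-3-yl]methanol | COc1ccc(C[C@H]2COC[C@H]2CO)cc1O[Si](C(C)C)(C(C)C)C(C)C | intermediate
11 | (3S,4R)-4-[[4-methoxy-3-(triisopropylsilyloxy)phenyl]methyl]oxolane-3-carbaldehyde | COc1ccc(C[C@H]2COC[C@H]2C=O)cc1O[Si](C(C)C)(C(C)C)C(C)C | intermediate
12 | [4-methoxy-3-(triisopropylsilyloxy)phenyl]magnesium bromide | COc1ccc([Mg]Br)cc1O[Si](C(C)C)(C(C)C)C(C)C | intermediate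
13 | (S)-[4-methoxy-3-(triisopropylsilyloxy)phenyl][(3S,4R)-4-[[4-methoxy-3-(triisopropylsilyloxy)phenyl]methyl]oxolan-3-yl]methanol | COc1ccc(C[C@H]2COC[C@H]2[C@H](O)c2ccc(OC)c(O[Si](C(C)C)(C(C)C)C(C)C)c2)cc1O[Si](C(C)C)(C(C)C)C(C)C | intermediate
14 | (S)-(3-hydroxy-4-methoxyphenyl)[(3S,4R)-4-[(3-hydroxy-4-methoxyphenyl)methyl]oxolan-3-yl]methanol | COc1ccc(C[C@H]2COC[C@H]2[C@H](O)c2ccc(OC)c(O)c2)cc1O | target

**Step count and risks**

Total steps: 9. Longest linear sequence: 8 steps (steps 2–9, from 3). Step 1 is the only off-line step, and its product 2 enters twice (steps 4 and 8).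

Step 4. The catalyst may discriminate poorly between the two enantiotopic acyl C–O bonds, or aryl transfer from zinc may be slow so that the arylzinc is lost by protonation. The fallback sets out from 5 and comes back at 10. Anhydride 5 is opened with methanol in the presence of a cinchona alkaloid (quinidine or quinine, toluene, low temperature) to the hemiester (3R,4S)-4-(methoxycarbonyl)oxolane-3-carboxylic acid F1. Its free acid is turned with ethanethiol, DCC and DMAP into the thioester methyl (3S,4R)-4-(ethylsulfanylcarbonyl)oxolane-3-carboxylate F2. A Fukuyama coupling of F2 with arylzinc 7 (PdCl2(PPh3)2, THF/toluene) forms the same aryl–C(=O) bond and should give the keto ester methyl (3S,4R)-4-[4-methoxy-3-(triisopropylsilyloxy)benzoyl]oxolane-3-carboxylate F3. Hydrogenolysis as in step 5 gives methyl (3S,4R)-4-[[4-methoxy-3-(triisopropylsilyloxy)phenyl]methyl]oxolane-3-carboxylate F4, and LiBH4 reduces F4 to 10.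

Step 5. The reduction may stop at the benzylic alcohol or lactone stage, or the centre next to the ketone may epimerise by acid-catalysed enolisation during long contact with warm acid. The fallback sets out from 8 and comes back at 9. The ketone is reduced with NaBH4 at 0 °C and the hydroxy acid is closed on acidification to the cis-fused lactone (1S,5R)-4-[4-methoxy-3-(triisopropylsilyloxy)phenyl]-3,7-dioxabicyclo[3.3.0]octan-2-one F5 (both epimers at C-4), in which C3 and C4 are locked cis. Ionic hydrogenolysis of the benzylic C–O bond (Et3SiH, TFA, CH2Cl2) should then give 9.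

Step 8. Facial selectivity at the aldehyde may be poor, or the basic Grignard reagent may enolise the cis aldehyde and epimerise C3. The fallback sets out from 9 and comes back at 13. Acid 9 is converted (MeNHOMe·HCl, EDC, base) into the Weinreb amide (3S,4R)-N-methoxy-N-methyl-4-[[4-methoxy-3-(triisopropylsilyloxy)phenyl]methyl]oxolane-3-carboxamide F6. Grignard reagent 12 adds once to give the ketone [4-methoxy-3-(triisopropylsilyloxy)phenyl][(3S,4R)-4-[[4-methoxy-3-(triisopropylsilyloxy)phenyl]methyl]oxolan-3-yl]methanone F7. A CBS reduction with Me-CBS of the appropriate handedness and BH3·THF then sets the carbinol centre under reagent control and should give 13.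

**Further compounds**

F1 | step 4 | (3R,4S)-4-(methoxycarbonyl)oxolane-3-carboxylic acid | OC(=O)[C@H]1COC[C@H]1C(=O)OC
F2 | step 4 | methyl (3S,4R)-4-(ethylsulfanylcarbonyl)oxolane-3-carboxylate | CCSC(=O)[C@H]1COC[C@H]1C(=O)OC
F3 | step 4 | methyl (3S,4R)-4-[4-methoxy-3-(triisopropylsilyloxy)benzoyl]oxolane-3-carboxylate | COc1ccc(C(=O)[C@H]2COC[C@H]2C(=O)OC)cc1O[Si](C(C)C)(C(C)C)C(C)C
F4 | step 4 | methyl (3S,4R)-4-[[4-methoxy-3-(triisopropylsilyloxy)phenyl]methyl]oxolane-3-carboxylate | COc1ccc(C[C@H]2COC[C@H]2C(=O)OC)cc1O[Si](C(C)C)(C(C)C)C(C)C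
F5 | step 5 | (1S,5R)-4-[4-methoxy-3-(triisopropylsilyloxy)phenyl]-3,7-dioxabicyclo[3.3.0]octan-2-one (both epimers at C-4) | O=C1OC(c2ccc(OC)c(O[Si](C(C)C)(C(C)C)C(C)C)c2)[C@H]2COC[C@H]21
F6 | step 8 | (3S,4R)-N-methoxy-N-methyl-4-[[4-methoxy-3-(triisopropylsilyloxy)phenyl]methyl]oxolane-3-carboxamide | COc1ccc(C[C@H]2COC[C@H]2C(=O)N(C)OC)cc1O[Si](C(C)C)(C(C)C)C(C)C
F7 | step 8 | [4-methoxy-3-(triisopropylsilyloxy)phenyl][(3S,4R)-4-[[4-methoxy-3-(triisopropylsilyloxy)phenyl]methyl]oxolan-3-yl]methanone | COc1ccc(C[C@H]2COC[C@H]2C(=O)c2ccc(OC)c(O[Si](C(C)C)(C(C)C)C(C)C)c2)cc1O[Si](C(C)C)(C(C)C)C(C)C
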